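## Analysis of the target

Target 14 is a 2,3-dihydrobenzofuran. Benzene ring A (C3a, C4 to C7, C7a) is fused to dihydrofuran ring B (O1, C2, C3); ring A carries a free hydroxyl at C7 and an (E)-propenoic acid at C5, C2 carries the 3,4-dimethoxyphenyl ring C, and C3 a CH2OH group. The only stereocentres are the neighbours C2 (R) and C3 (S), whose substituents stand trans on ring B. The two centres are unequal. C2 is an aryl ether carbon benzylic to a 4-methoxy-substituted ring, so the C2–O1 bond ionises in acid and C2 can settle into the more stable trans arrangement. C3 carries only carbon and hydrogen, cannot be corrected afterwards and must be set with absolute control. Sensitive points are the phenolic, electron-rich ring A (oxidation), the acid-labile C2–O1 bond with the C3–H next to it (elimination, dehydrogenation of ring B), and three protic groups that invite long protecting-group detours. The strategy rests on the fragment O–C2–C3–CH2–O: C3 bears a one-carbon oxygenated branch and C2 an oxygen, which is what a Prins addition of formaldehyde leaves on the two carbons of a C2=C3 double bond, here that of an (E)-stilbene built from rings A and C.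

## Retrosynthetic reasoning

**14 ⇒ 11 + 12.** The Cα=Cβ bond of the propenoic acid is cut first. A Knoevenagel–Doebner condensation of aldehyde 11 with malonic acid 12 delivers the free (E)-acid directly (through 13), tolerates the free phenol and the primary alcohol, and keeps the conjugated acid out of every acidic, basic and hydride step before it.

**11 ⇒ 10 ⇒ 9.** The formyl carbon is traced through triol 10 to the ester carbon of 9. An ester is wanted at C5 during the earlier steps because it withdraws electron density from ring A; the forward steps are a hydride reduction and a benzylic oxidation that must leave the saturated CH2OH at C3 alone.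

**9 ⇒ 7.** The O1–C2 bond is cut, and the oxygen on C2 and the oxygen of the CH2OH arm are joined through one methylene group, giving the 1,3-dioxane 7 (dioxane C4 = target C2, C5 = target C3, C6 = the hydroxymethyl carbon). The cut is made here because C2–O is the one bond of ring B that acid can exchange. In the forward direction, acid must ionise the benzylic C4–O3 bond, the neighbouring hydroxyl of ring A must capture the cation trans to the C3 substituent, and hemiformal 8 must release formaldehyde 5. What is gained is that C2 need not be controlled in the key step; only C3 matters.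

**7 ⇒ 6.** The two hydroxyls of ring A are masked as pivalate esters in 6. They make ring A a poor cation stabiliser, keep the hydroxyl away from formaldehyde and from the Prins cation, and are removed by transesterification without touching the dioxane.

**6 ⇒ 4 + two molecules of 5.** The C5–C6 and C4–O3 bonds of the dioxane are cut, which returns the (E)-stilbene 4 and two units of formaldehyde 5. This is the only disconnection that creates the C3 stereocentre in the step that forms its C–C bond, from an achiral alkene, with a catalyst. The forward reaction must put the carbon on the alkene carbon bearing ring A, the oxygen on the one bearing ring C, and select one face.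

**4 ⇒ 2 + 3, and 2 ⇒ 1.** The aryl–vinyl bond is cut. A Heck reaction joins aryl bromide 2 to 3,4-dimethoxystyrene 3 with E geometry, and 2 is the bis-pivalate of bromocatechol ester 1. The precursor of the key step is thus reached in two routine steps.

## Alternatives that were turned down

**Alternative 1:** Both bonds to C2 in ring B are cut (C2–C3 and O1–C2). C2 with ring C becomes a benzylic sulfonium ylide on a chiral sulfide, and O1, ring A and C3 with its protected CH2OH arm become an ortho-quinone methide released from a phenolic sulfone. In the forward step Cs2CO3 frees both partners, the ylide carbon adds to the exocyclic carbon (C3), and the phenoxide displaces the sulfide at C2, giving A1, (2R,3S)-5-bromo-3-[(tert-butyldiphenylsilyloxy)methyl]-2-(3,4-dimethoxyphenyl)-7-(methoxymethoxy)-2,3-dihydrobenzofuran.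
- For: ring B and both centres form in one step, directly trans, by a reaction class that is established for ortho-quinone methides. The C5 bromide of A1 reaches the acrylate by a single Heck reaction. On directness of ring formation and on precedent this alternative is stronger than the chosen route.
- Against: the quinone methide needed here has an alkyl group with a β-oxygen on its exocyclic carbon, and such species tautomerise to vinylphenols or eliminate instead of waiting for a nucleophile. The electron-rich benzyl ylide is only semi-stabilised and forms reluctantly with a carbonate base. The chiral information sits on sulfur, yet the irreparable centre is C3, set by face selection on a transient planar species. A stoichiometric chiral sulfide is consumed, both partners need several steps, and removal of the methoxymethyl group needs acid that threatens C2–O1.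
- In its place the chosen route offers catalytic control at C3 from a stilbene made in two steps, and no protecting groups beyond two pivalates.

**Alternative 2:** Only O1–C2 is cut. The precursor is an open chain in which C3 already has its configuration and C2 is still a CH2 group next to ring C. DDQ abstracts hydride from that CH2 and the C7a hydroxyl captures the cation, giving A2, methyl (E)-3-[(2R,3S)-3-(acetoxymethyl)-2-(3,4-dimethoxyphenyl)-7-(triisopropylsilyloxy)-2,3-dihydrobenzofuran-5-yl]acrylate.
- For: the acrylate is already in place, C2 follows from C3, and only deprotections remain, so the endgame is shorter than the one chosen here.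
- Against: the strategy leaves the hard problem unsolved. The C3 centre, flanked only by carbon, must be made beforehand by a separate asymmetric sequence. The oxidation is also badly matched to the substrate: the free hydroxyl on ring A is itself oxidised by DDQ, and the C2–H of the product (α to oxygen and benzylic to the same ring C) is a better hydride donor than the starting CH2, so dehydrogenation to the benzofuran would erase both centres.
- The chosen route sets C3 catalytically in the C–C bond-forming step and closes ring B without an oxidant.

**Alternative 3:** The C2–aryl bond to ring C and the C3–C3a bond are cut, giving three components: an (E)-alkenyl boronic ester carrying the silyloxymethyl group, the aryllithium of ring C, and an aryl triflate of ring A. The boron ate complex reacts under Pd(OAc)2 and MandyPhos; ring C migrates from boron to C2 while palladium delivers ring A to C3, giving A3, methyl 7-[(2S,3R)-1-(tert-butyldimethylsilyloxy)-3-(3,4-dimethoxyphenyl)-3-(4,4,5,5-tetramethyl-1,3,2-dioxaborolan-2-yl)propan-2-yl]-2,2-dimethylbenzo[d][1,3]dioxole-5-carboxylate.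
- For: two C–C bonds and both centres form in one catalytic enantioselective step, and the C–B bond is oxidised with retention. On convergence and on precedent for enantiocontrol within its reaction class it is stronger than the chosen route.
- Against: alkenyl boronates substituted at the β-carbon are the slow substrates of this coupling, and direct Suzuki coupling competes. The triflate is ortho-substituted. After the coupling come oxidation, acetonide removal, ring closure, desilylation and the full ester-to-acrylic-acid sequence. The C2 centre that was set with effort is finally re-equilibrated.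
- The chosen route is shorter, uses formaldehyde as the C1 source, and spends its stereocontrol only on C3.

Key step: step 3

Assumption: the sense of induction of the chiral acid on a 1,2-diaryl alkene cannot be predicted, so step 3 is written with the catalyst antipode that forms the C–CH2 bond on the Si face of the alkene carbon bearing ring A; 1 is taken as a purchased compound.

## Route

**Step 1**
Reactants: 1 methyl 3-bromo-4,5-dihydroxybenzoate
Product: 2 methyl 3-bromo-4,5-bis(pivaloyloxy)benzoate
Conditions: PivCl (3 equiv), Et3N, DMAP (cat.), CH2Cl2, 0 °C to 40 °C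
Reagents that add atoms: pivaloyl chloride, CC(C)(C)C(=O)Cl
Why: DMAP-catalysed O-acylation esterifies both phenols, including the hindered one between bromine and the second acyloxy group; the pivalates deactivate ring A and mask the hydroxyl that would otherwise react with formaldehyde or intercept the Prins cation.

**Step 2**
Reactants: 2 methyl 3-bromo-4,5-bis(pivaloyloxy)benzoate, 3 3,4-dimethoxystyrene
Product: 4 methyl (E)-3-[2-(3,4-dimethoxyphenyl)ethenyl]-4,5-bis(pivaloyloxy)benzoate
Conditions: Pd(OAc)2 (5 mol %), P(o-tol)3, Et3N, DMF, 100 °C
Reagents that add atoms: none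
Why: Heck reaction: Pd(OAc)2 is reduced to zerovalent palladium, which inserts into the C–Br bond; syn carbopalladation at the unsubstituted styrene carbon and syn β-hydride elimination give the (E)-1,2-diarylethene, and Et3N takes up HBr without cleaving the pivalates.

**Step 3**
Reactants: 4 methyl (E)-3-[2-(3,4-dimethoxyphenyl)ethenyl]-4,5-bis(pivaloyloxy)benzoate, 5 formaldehyde (as paraformaldehyde)
Product: 6 methyl 3-[(4S,5S)-4-(3,4-dimethoxyphenyl)-1,3-dioxan-5-yl]-4,5-bis(pivaloyloxy)benzoate
Conditions: (CH2O)n (5 equiv), confined chiral imino-imidodiphosphate (iIDP) acid [(3,3'-Ar2-BINOL)P(=O)–NH–P(=NSO2CF3)(3,3'-Ar2-BINOL), 5 mol %], cyclohexane–CHCl3, 20–40 °C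
Reagents that add atoms: formaldehyde (the second CH2O unit of the dioxane, taken from the same excess of paraformaldehyde), C=O
Why: Proposed new method: a formaldehyde dimer protonated inside the chiral pocket (an HOCH2–O–CH2+ oxocarbenium built from two CH2O units) is attacked by the alkene carbon bearing ring A, so that positive charge builds on the carbon stabilised by the 4-methoxy group of ring C, and the hydroxyl oxygen of the second formaldehyde unit closes onto that carbon; the closest known reactions are the iIDP-catalysed asymmetric Prins reaction of styrenes with paraformaldehyde to 4-aryl-1,3-dioxanes and the classical Prins reaction of (E)-1-arylpropenes. The dioxane ring closes as a [4+2]-type annulation of the C–O–C–O unit with the alkene, concerted but asynchronous, C5–C6 forming ahead of C4–O3 (in the stepwise limit a 6-exo-trig capture of the quinoid 4-methoxybenzylic cation). The centre at dioxane C5 (C3 of the target) is set by the catalyst, which must deliver the electrophile to the Si face of that alkene carbon to give 5S. The centre at C4 follows from suprafacial addition to the (E)-alkene, which places the aryl groups trans (4S); if the cation lived long enough to rotate, the trans-diequatorial dioxane would still be favoured, and this centre is re-set in step 5 anyway. The regioselectivity that the step needs is secured by the substrate: ring C with its para-methoxy group stabilises the cation far better than ring A with two acyloxy groups and an ester. The moderately acidic iIDP is chosen over the stronger imidodiphosphorimidates so that neither hydroxymethylation of ring C nor ionisation of the product's benzylic C–O bond competes.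

**Step 4**
Reactants: 6 methyl 3-[(4S,5S)-4-(3,4-dimethoxyphenyl)-1,3-dioxan-5-yl]-4,5-bis(pivaloyloxy)benzoate
Product: 7 methyl 3-[(4S,5S)-4-(3,4-dimethoxyphenyl)-1,3-dioxan-5-yl]-4,5-dihydroxybenzoate
Conditions: K2CO3 (3 equiv), degassed MeOH, 0 °C to rt, Ar; then aq. NH4Cl
Reagents that add atoms: none
Why: Base-mediated transesterification cleaves the activated aryl pivalates, while the methyl benzoate is degenerate in methanol and the formaldehyde acetal is inert to base; exclusion of air protects the catecholate.

**Step 5**
Reactants: 7 methyl 3-[(4S,5S)-4-(3,4-dimethoxyphenyl)-1,3-dioxan-5-yl]-4,5-dihydroxybenzoate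
Product: 9 methyl (2R,3S)-2-(3,4-dimethoxyphenyl)-7-hydroxy-3-(hydroxymethyl)-2,3-dihydro-1-benzofuran-5-carboxylate, via hemiformal 8 (not isolated)
Conditions: CF3CO2H (10 equiv), CH2Cl2–H2O (20:1), 0 °C to rt; then aq. NaHCO3
Reagents that add atoms: none
Why: Acid ionises the dioxane C4–O3 bond by an SN1 path (the ionisation that cleaves 4-methoxybenzyl-type ethers), the ortho hydroxyl of ring A captures the cation by 5-exo-trig closure, and hemiformal 8 gives up formaldehyde to the aqueous phase. Because C2–O1 re-ionises under the same conditions, C2 should settle trans to the C3 substituent (2R) under thermodynamic control, while C3 is not touched. Should hydrolysis of the acetal to the free benzylic alcohol run first, the same benzylic cation and the same ring closure follow.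

**Step 6**
Reactants: 9 methyl (2R,3S)-2-(3,4-dimethoxyphenyl)-7-hydroxy-3-(hydroxymethyl)-2,3-dihydro-1-benzofuran-5-carboxylate
Product: 10 (2R,3S)-2-(3,4-dimethoxyphenyl)-3,5-bis(hydroxymethyl)-2,3-dihydro-1-benzofuran-7-ol
Conditions: DIBAL-H (6 equiv), THF, −78 °C to 0 °C; aq. Rochelle salt
Reagents that add atoms: none
Why: Hydride reduction of the ester to the primary alcohol; the phenol and alcohol are first converted into inert aluminium alkoxides by the excess reagent, and aryl ethers and the C2–O1 bond are not cleaved at this temperature.

**Step 7**
Reactants: 10 (2R,3S)-2-(3,4-dimethoxyphenyl)-3,5-bis(hydroxymethyl)-2,3-dihydro-1-benzofuran-7-ol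
Product: 11 (2R,3S)-2-(3,4-dimethoxyphenyl)-7-hydroxy-3-(hydroxymethyl)-2,3-dihydro-1-benzofuran-5-carbaldehyde
Conditions: activated MnO2 (excess), EtOAc, rt
Reagents that add atoms: none
Why: MnO2 oxidises benzylic alcohols selectively; the saturated CH2OH at C3 is not activated, and the C7 hydroxyl is meta to the carbinol, so no quinone methide pathway is open.

**Step 8**
Reactants: 11 (2R,3S)-2-(3,4-dimethoxyphenyl)-7-hydroxy-3-(hydroxymethyl)-2,3-dihydro-1-benzofuran-5-carbaldehyde, 12 malonic acid
Product: 14 (E)-3-[(2R,3S)-2-(3,4-dimethoxyphenyl)-7-hydroxy-3-(hydroxymethyl)-2,3-dihydro-1-benzofuran-5-yl]prop-2-enoic acid, via arylidenemalonic acid 13 (not isolated)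
Conditions: pyridine, piperidine (cat.), 85 °C; aq. NaOH, then aq. HCl work-up
Reagents that add atoms: none
Why: Knoevenagel–Doebner condensation: piperidine-catalysed condensation gives 13, which decarboxylates in hot pyridine to the (E)-acid; free phenol and alcohol are tolerated as in the classical preparation of hydroxycinnamic acids, and the basic work-up would hydrolyse any malonate ester formed at the primary alcohol.

## Compound list

1 | methyl 3-bromo-4,5-dihydroxybenzoate | COC(=O)c1cc(O)c(O)c(Br)c1 | starting material
2 | methyl 3-bromo-4,5-bis(pivaloyloxy)benzoate | COC(=O)c1cc(Br)c(OC(=O)C(C)(C)C)c(OC(=O)C(C)(C)C)c1 | intermediate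
3 | 3,4-dimethoxystyrene | C=Cc1ccc(OC)c(OC)c1 | starting material
4 | methyl (E)-3-[2-(3,4-dimethoxyphenyl)ethenyl]-4,5-bis(pivaloyloxy)benzoate | COC(=O)c1cc(/C=C/c2ccc(OC)c(OC)c2)c(OC(=O)C(C)(C)C)c(OC(=O)C(C)(C)C)c1 | intermediate
5 | formaldehyde (used as paraformaldehyde) | C=O | starting material
6 | methyl 3-[(4S,5S)-4-(3,4-dimethoxyphenyl)-1,3-dioxan-5-yl]-4,5-bis(pivaloyloxy)benzoate | COc1ccc([C@H]2OCOC[C@@H]2c2cc(C(=O)OC)cc(OC(=O)C(C)(C)C)c2OC(=O)C(C)(C)C)cc1OC | intermediate
7 | methyl 3-[(4S,5S)-4-(3,4-dimethoxyphenyl)-1,3-dioxan-5-yl]-4,5-dihydroxybenzoate | COc1ccc([C@H]2OCOC[C@@H]2c2cc(C(=O)OC)cc(O)c2O)cc1OC | intermediate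
8 | methyl (2R,3S)-2-(3,4-dimethoxyphenyl)-7-hydroxy-3-[(hydroxymethoxy)methyl]-2,3-dihydro-1-benzofuran-5-carboxylate | COc1ccc([C@@H]2Oc3c(O)cc(C(=O)OC)cc3[C@H]2COCO)cc1OC | intermediate (not isolated)
9 | methyl (2R,3S)-2-(3,4-dimethoxyphenyl)-7-hydroxy-3-(hydroxymethyl)-2,3-dihydro-1-benzofuran-5-carboxylate | COc1ccc([C@@H]2Oc3c(O)cc(C(=O)OC)cc3[C@H]2CO)cc1OC | intermediate
10 | (2R,3S)-2-(3,4-dimethoxyphenyl)-3,5-bis(hydroxymethyl)-2,3-dihydro-1-benzofuran-7-ol | COc1ccc([C@@H]2Oc3c(O)cc(CO)cc3[C@H]2CO)cc1OC | intermediate
11 | (2R,3S)-2-(3,4-dimethoxyphenyl)-7-hydroxy-3-(hydroxymethyl)-2,3-dihydro-1-benzofuran-5-carbaldehyde | COc1ccc([C@@H]2Oc3c(O)cc(C=O)cc3[C@H]2CO)cc1OC | intermediate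
12 | malonic acid | OC(=O)CC(=O)O | starting material
13 | 2-{[(2R,3S)-2-(3,4-dimethoxyphenyl)-7-hydroxy-3-(hydroxymethyl)-2,3-dihydro-1-benzofuran-5-yl]methylidene}propanedioic acid | COc1ccc([C@@H]2Oc3c(O)cc(C=C(C(=O)O)C(=O)O)cc3[C@H]2CO)cc1OC | intermediate (not isolated)
14 | (E)-3-[(2R,3S)-2-(3,4-dimethoxyphenyl)-7-hydroxy-3-(hydroxymethyl)-2,3-dihydro-1-benzofuran-5-yl]prop-2-enoic acid | COc1ccc([C@@H]2Oc3c(O)cc(/C=C/C(=O)O)cc3[C@H]2CO)cc1OC | target

## Step count and least certain steps

Total: 8 steps. Longest linear sequence: 8 steps (1 to 14); 3, 5 and 12 enter as single components.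

**Step 3 (key step, proposed new method).** The alkene may be too hindered for the confined pocket or too weakly nucleophilic, so that no turnover occurs. Face selection may be poor on a substrate class the catalyst was not shaped for. Formaldehyde may hydroxymethylate ring C instead. The fallback uses known chemistry, sets out from 1 and comes back to the route at 10. The more acidic 4-hydroxyl of 1 (para to the ester) is alkylated with 3,4-dimethoxybenzyl chloride (K2CO3, DMF) to methyl 3-bromo-4-[(3,4-dimethoxybenzyl)oxy]-5-hydroxybenzoate F1, and pivaloylation of the remaining phenol gives methyl 3-bromo-4-[(3,4-dimethoxybenzyl)oxy]-5-(pivaloyloxy)benzoate F2. Palladium-catalysed coupling of F2 with the Reformatsky reagent BrZnCH2CO2Me [Pd(dba)2, P(t-Bu)3, THF] gives methyl 4-[(3,4-dimethoxybenzyl)oxy]-3-(2-methoxy-2-oxoethyl)-5-(pivaloyloxy)benzoate F3, and Regitz diazo transfer (4-acetamidobenzenesulfonyl azide, DBU, MeCN) gives methyl 3-(1-diazo-2-methoxy-2-oxoethyl)-4-[(3,4-dimethoxybenzyl)oxy]-5-(pivaloyloxy)benzoate F4. Enantioselective intramolecular carbene C–H insertion into the benzylic ether CH2 with Rh2(S-PTTL)4 [dirhodium tetrakis(N-phthaloyl-(S)-tert-leucinate)], or its antipode as required for 2R, closes ring B as the cis diester dimethyl (2R,3S)-2-(3,4-dimethoxyphenyl)-7-(pivaloyloxy)-2,3-dihydro-1-benzofuran-3,5-dicarboxylate F5. NaOMe in MeOH then epimerises C3 to the trans series and removes the pivalate, giving dimethyl (2R,3R)-2-(3,4-dimethoxyphenyl)-7-hydroxy-2,3-dihydro-1-benzofuran-3,5-dicarboxylate F6, and LiAlH4 reduces both esters of F6 to 10.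

**Step 5.** Proton loss from the benzylic cation and re-protonation would erode the configuration at C3. The liberated formaldehyde may hydroxymethylate the electron-rich rings, and release of the hemiformal may be incomplete. The fallback sets out from 7 and comes back at 9; it separates removal of the C1 unit from ring closure. HCl in MeOH converts 7 by benzylic solvolysis and acetal exchange into the open-chain ether methyl 3-[(2S)-1-(3,4-dimethoxyphenyl)-3-hydroxy-1-methoxypropan-2-yl]-4,5-dihydroxybenzoate F7 (both epimers at the benzylic carbon), the methylene leaving as its volatile dimethyl acetal. F7, now free of formaldehyde, is closed with catalytic TsOH in dry CH2Cl2 over 4 Å molecular sieves at low temperature to 9.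

**Step 7.** Oxidative coupling of the free C7 phenol on the oxide surface, or loss of the polar triol by adsorption, may compete with the benzylic oxidation. The fallback sets out from 9 and comes back at 11; it reaches the aldehyde by reduction instead of oxidation. Compound 9 is converted with MeNH(OMe)·HCl and excess i-PrMgCl (THF, −20 °C) into the Weinreb amide (2R,3S)-2-(3,4-dimethoxyphenyl)-7-hydroxy-3-(hydroxymethyl)-N-methoxy-N-methyl-2,3-dihydro-1-benzofuran-5-carboxamide F8. DIBAL-H at −78 °C then stops at the chelated hemiaminal and gives 11 on work-up.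

**Step 2.** Oxidative addition at the bromide flanked by an acyloxy group may be slow, so that thermal polymerisation of the electron-rich styrene or insertion with the opposite regiochemistry takes over. The fallback sets out from 3 (with 2) and comes back at 4. Cross-metathesis of 3 with vinylboronic acid pinacol ester using the second-generation Grubbs catalyst (H2IMes)(PCy3)Cl2Ru=CHPh gives (E)-2-[2-(3,4-dimethoxyphenyl)ethenyl]-4,4,5,5-tetramethyl-1,3,2-dioxaborolane F9. Suzuki–Miyaura coupling of F9 with 2 [PdCl2(dppf), K3PO4, dioxane, 80 °C] fixes both the position and the E geometry of the double bond and gives 4.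

## Further compounds

F1 | step 3 | methyl 3-bromo-4-[(3,4-dimethoxybenzyl)oxy]-5-hydroxybenzoate | COC(=O)c1cc(O)c(OCc2ccc(OC)c(OC)c2)c(Br)c1
F2 | step 3 | methyl 3-bromo-4-[(3,4-dimethoxybenzyl)oxy]-5-(pivaloyloxy)benzoate | COC(=O)c1cc(Br)c(OCc2ccc(OC)c(OC)c2)c(OC(=O)C(C)(C)C)c1
F3 | step 3 | methyl 4-[(3,4-dimethoxybenzyl)oxy]-3-(2-methoxy-2-oxoethyl)-5-(pivaloyloxy)benzoate | COC(=O)Cc1cc(C(=O)OC)cc(OC(=O)C(C)(C)C)c1OCc1ccc(OC)c(OC)c1
F4 | step 3 | methyl 3-(1-diazo-2-methoxy-2-oxoethyl)-4-[(3,4-dimethoxybenzyl)oxy]-5-(pivaloyloxy)benzoate | COC(=O)C(=[N+]=[N-])c1cc(C(=O)OC)cc(OC(=O)C(C)(C)C)c1OCc1ccc(OC)c(OC)c1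
F5 | step 3 | dimethyl (2R,3S)-2-(3,4-dimethoxyphenyl)-7-(pivaloyloxy)-2,3-dihydro-1-benzofuran-3,5-dicarboxylate | COc1ccc([C@@H]2Oc3c(OC(=O)C(C)(C)C)cc(C(=O)OC)cc3[C@@H]2C(=O)OC)cc1OC
F6 | step 3 | dimethyl (2R,3R)-2-(3,4-dimethoxyphenyl)-7-hydroxy-2,3-dihydro-1-benzofuran-3,5-dicarboxylate | COc1ccc([C@@H]2Oc3c(O)cc(C(=O)OC)cc3[C@H]2C(=O)OC)cc1OC
F7 | step 5 | methyl 3-[(2S)-1-(3,4-dimethoxyphenyl)-3-hydroxy-1-methoxypropan-2-yl]-4,5-dihydroxybenzoate (both epimers at C1) | COC(c1ccc(OC)c(OC)c1)[C@H](CO)c1cc(C(=O)OC)cc(O)c1O
F8 | step 7 | (2R,3S)-2-(3,4-dimethoxyphenyl)-7-hydroxy-3-(hydroxymethyl)-N-methoxy-N-methyl-2,3-dihydro-1-benzofuran-5-carboxamide | COc1ccc([C@@H]2Oc3c(O)cc(C(=O)N(C)OC)cc3[C@H]2CO)cc1OC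
F9 | step 2 | (E)-2-[2-(3,4-dimethoxyphenyl)ethenyl]-4,4,5,5-tetramethyl-1,3,2-dioxaborolane | COc1ccc(/C=C/B2OC(C)(C)C(C)(C)O2)cc1OC
A1 | alternative 1 | (2R,3S)-5-bromo-3-[(tert-butyldiphenylsilyloxy)methyl]-2-(3,4-dimethoxyphenyl)-7-(methoxymethoxy)-2,3-dihydrobenzofuran | COc1ccc([C@@H]2Oc3c(OCOC)cc(Br)cc3[C@H]2CO[Si](c4ccccc4)(c4ccccc4)C(C)(C)C)cc1OC
A2 | alternative 2 | methyl (E)-3-[(2R,3S)-3-(acetoxymethyl)-2-(3,4-dimethoxyphenyl)-7-(triisopropylsilyloxy)-2,3-dihydrobenzofuran-5-yl]acrylate | COc1ccc([C@@H]2Oc3c(O[Si](C(C)C)(C(C)C)C(C)C)cc(/C=C/C(=O)OC)cc3[C@H]2COC(C)=O)cc1OC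
A3 | alternative 3 | methyl 7-[(2S,3R)-1-(tert-butyldimethylsilyloxy)-3-(3,4-dimethoxyphenyl)-3-(4,4,5,5-tetramethyl-1,3,2-dioxaborolan-2-yl)propan-2-yl]-2,2-dimethylbenzo[d][1,3]dioxole-5-carboxylate | COc1ccc([C@H](B2OC(C)(C)C(C)(C)O2)[C@H](CO[Si](C)(C)C(C)(C)C)c2cc(C(=O)OC)cc3OC(C)(C)Oc23)cc1OC
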